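**Assumption:** the target SMILES has no stereocentre and no E/Z-stereogenic double bond, so it is one achiral compound and no enantiocontrol is needed.

## Retrosynthetic overview

- The butenolide ring is opened at the lactone O–C7a bond (C–O) and the C3=C3a double bond is rehydrated. This leads back to a quinol β-hydroxy ester in which a methoxy group sits on the carbon that will become C7a.
- The quinol ester is disconnected at C3–C3a: 1,2-aldol addition of a 4-hydroxyphenylacetate enolate to one carbonyl of symmetric 2,5-dimethoxy-3,6-diphenyl-1,4-benzoquinone.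
- The quinone comes from a double Suzuki coupling of 2,5-dibromo-3,6-dimethoxy-1,4-benzoquinone with phenylboronic acid; the dibromide comes from bromanil and methoxide.
- Ring order: the six-membered ring is bought (bromanil), the two phenyl rings are attached, and the butenolide ring is formed last by C–O closure.

## Route

**Step 1**
Reactants: 1 tetrabromo-1,4-benzoquinone (bromanil)
Product: 2 2,5-dibromo-3,6-dimethoxy-1,4-benzoquinone
Conditions: NaOMe (2.05 equiv), MeOH, 0 °C → rt
Reagents that add atoms: sodium methoxide, [Na+].[O-]C
Why: Two addition–elimination (SNV) substitutions of bromide by methoxide; the first methoxy group deactivates its own enone as a vinylogous ester, so the second goes to the para carbon and gives the 2,5-pattern.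

**Step 2**
Reactants: 2 2,5-dibromo-3,6-dimethoxy-1,4-benzoquinone; 3 phenylboronic acid (2.5 equiv)
Product: 4 2,5-dimethoxy-3,6-diphenyl-1,4-benzoquinone
Conditions: Pd(dppf)Cl2 (5 mol %), K2CO3, 1,4-dioxane (water-lean), 90 °C
Reagents that add atoms: none
Why: Double Suzuki–Miyaura coupling at the activated β-bromo-enone C–Br bonds; water-lean conditions protect the base-sensitive vinylogous ester methoxy groups.

**Step 3**
Reactants: 5 tert-butyl 2-(4-hydroxyphenyl)acetate (1.1 equiv); 4 2,5-dimethoxy-3,6-diphenyl-1,4-benzoquinone
Product: 7 tert-butyl 2-(1-hydroxy-2,5-dimethoxy-4-oxo-3,6-diphenylcyclohexa-2,5-dien-1-yl)-2-(4-hydroxyphenyl)acetate (racemic mixture of diastereomers), via dilithium enolate-phenoxide 6 (not isolated)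
Conditions: LDA (2.2 equiv), THF, –78 °C; then 4, THF, –78 °C; AcOH, –78 °C
Reagents that add atoms: none
Why: Kinetic aldol 1,2-addition of a lithium ester enolate to a quinone carbonyl, assisted by Li chelation between C=O and the neighbouring OMe (the mode known for organolithium additions to 2,5-dialkoxyquinones and ester-enolate additions to benzoquinone); the two carbonyls of 4 are equivalent, the quinol and α-carbon stereocentres form without control, and both are erased in step 4.

**Step 4**
Reactants: 7 tert-butyl 2-(1-hydroxy-2,5-dimethoxy-4-oxo-3,6-diphenylcyclohexa-2,5-dien-1-yl)-2-(4-hydroxyphenyl)acetate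
Product: 10 3-(4-hydroxyphenyl)-5-methoxy-4,7-diphenyl-1-benzofuran-2,6-dione (5-O-methylxylerythrin), via free carboxylic acid 8 (not isolated), via 3a-hydroxy lactone 9 (not isolated)
Conditions: TFA/CH2Cl2 (1:3), 0 °C → rt, then 40 °C, N2 sweep
Reagents that add atoms: none
Why: Proposed new method: acid-triggered demethanolative lactonisation at a vinylogous ester carbon (intramolecular SNV by a carboxyl oxygen) coupled to aldol-type dehydration. TFA cleaves the tert-butyl ester to acid 8; protonation of the dienone carbonyl makes the β-methoxy enone carbon next to the quinol centre an oxocarbenium-like electrophile; the carboxyl oxygen adds 5-exo and methanol is expelled to give enol lactone 9; enol-assisted loss of the tertiary hydroxyl then gives the fully conjugated quinone methide lactone 10 as the thermodynamic sink. Only the methoxy group flanking the quinol carbon can form the five-membered ring, so the other one survives as 5-OMe. The closest known reaction types are acid-catalysed alkoxy exchange of β-alkoxy enones (vinylogous transesterification), addition–elimination of O- and N-nucleophiles on methoxyquinones, and the dehydration half of an acid-catalysed aldol condensation; no stereocentre remains.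

## Compound list

1 | tetrabromo-1,4-benzoquinone (bromanil) | O=C1C(Br)=C(Br)C(=O)C(Br)=C1Br | starting material
2 | 2,5-dibromo-3,6-dimethoxy-1,4-benzoquinone | COC1=C(Br)C(=O)C(OC)=C(Br)C1=O | intermediate
3 | phenylboronic acid | OB(O)c1ccccc1 | starting material
4 | 2,5-dimethoxy-3,6-diphenyl-1,4-benzoquinone | COC1=C(c2ccccc2)C(=O)C(OC)=C(c2ccccc2)C1=O | intermediate
5 | tert-butyl 2-(4-hydroxyphenyl)acetate | CC(C)(C)OC(=O)Cc1ccc(O)cc1 | starting material
6 | dilithium enolate-phenoxide of 5 | [Li+].[Li+].CC(C)(C)OC([O-])=Cc1ccc([O-])cc1 | intermediate (not isolated)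
7 | tert-butyl 2-(1-hydroxy-2,5-dimethoxy-4-oxo-3,6-diphenylcyclohexa-2,5-dien-1-yl)-2-(4-hydroxyphenyl)acetate, racemic, mixture of diastereomers (no configuration defined) | COC1=C(c2ccccc2)C(O)(C(c2ccc(O)cc2)C(=O)OC(C)(C)C)C(OC)=C(c2ccccc2)C1=O | intermediate
8 | 2-(1-hydroxy-2,5-dimethoxy-4-oxo-3,6-diphenylcyclohexa-2,5-dien-1-yl)-2-(4-hydroxyphenyl)acetic acid, racemic, mixture of diastereomers | COC1=C(c2ccccc2)C(O)(C(c2ccc(O)cc2)C(=O)O)C(OC)=C(c2ccccc2)C1=O | intermediate (not isolated)
9 | 3a-hydroxy-3-(4-hydroxyphenyl)-5-methoxy-4,7-diphenyl-3,3a-dihydro-1-benzofuran-2,6-dione, racemic, mixture of diastereomers | COC1=C(c2ccccc2)C2(O)C(c3ccc(O)cc3)C(=O)OC2=C(c2ccccc2)C1=O | intermediate (not isolated)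
10 | 3-(4-hydroxyphenyl)-5-methoxy-4,7-diphenyl-1-benzofuran-2,6-dione (achiral) | COC1=C(c2ccccc2)C2=C(c3ccc(O)cc3)C(=O)OC2=C(c2ccccc2)C1=O | target

## Step count and risks

Total step count: 4. Longest linear sequence: 4 (1 → 2 → 4 → 7 → 10).

**Step 4 (proposed new step).** The free β-hydroxy acid 8 could instead ionise at the quinol carbon and lose CO2 and water (decarboxylative dehydration to a benzylidene quinone methide), undergo retro-aldol cleavage, or stop before methanol is expelled. The fallback uses known chemistry, sets out from 4 and comes back at 10. Mono-demethylation of 4 (NaOH 1.1 equiv, aqueous dioxane, rt, then acidify) gives 2-hydroxy-5-methoxy-3,6-diphenyl-1,4-benzoquinone F4; the resulting hydroxyquinone anion resists a second hydrolysis. Heating F4 with commercial 4-hydroxyphenylacetic acid in Ac2O/NaOAc is the established Perkin-type O-acylation/intramolecular Knoevenagel condensation of hydroxyquinones with arylacetic acids. It can only close onto the carbonyl next to the acylated oxygen and gives 4-(5-methoxy-2,6-dioxo-4,7-diphenyl-2,6-dihydro-1-benzofuran-3-yl)phenyl acetate F5. Catalytic K2CO3 in MeOH at 0 °C with dilute HCl work-up removes the aryl acetate and gives 10.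

**Step 3.** The electron-rich dianion 6 may transfer an electron to the quinone, attack the methoxy-bearing carbon instead of the carbonyl, or the hindered aldolate may revert on warming. The fallback sets out from 5 and comes back at 7. Compound 5 is silylated twice in one flask (LDA 2.2 equiv, TMSCl 2.3 equiv, THF, –78 °C) to the neutral silyl ketene acetal 1-tert-butoxy-1-(trimethylsilyloxy)-2-[4-(trimethylsilyloxy)phenyl]ethene F3. A Mukaiyama aldol addition of F3 to 4 under chelating Lewis acid activation (MgBr2·OEt2 or BF3·OEt2, CH2Cl2, –78 °C) avoids basic and reducing conditions. Mild aqueous acid work-up removes the silyl groups and gives 7.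

**Step 2.** The bromoquinone can be reduced by Pd(0)/boronic acid, or its methoxy groups hydrolysed by base at 90 °C. The fallback sets out from 2 and comes back at 4. Reduction of 2 with Na2S2O4 (EtOAc/H2O) gives 2,5-dibromo-3,6-dimethoxybenzene-1,4-diol F1, a non-oxidising, base-stable aryl dibromide. Double Suzuki coupling of F1 with 3 (Pd(OAc)2/SPhos, K3PO4, toluene/H2O, 90 °C) gives 3,6-dimethoxy-2,5-diphenylbenzene-1,4-diol F2. Oxidation of F2 (FeCl3 or air, rt) returns quinone 4.

## Further compounds

F1 | step 2 | 2,5-dibromo-3,6-dimethoxybenzene-1,4-diol | COc1c(Br)c(O)c(OC)c(Br)c1O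
F2 | step 2 | 3,6-dimethoxy-2,5-diphenylbenzene-1,4-diol | COc1c(-c2ccccc2)c(O)c(OC)c(-c2ccccc2)c1O
F3 | step 3 | 1-tert-butoxy-1-(trimethylsilyloxy)-2-[4-(trimethylsilyloxy)phenyl]ethene (E/Z mixture) | CC(C)(C)OC(O[Si](C)(C)C)=Cc1ccc(O[Si](C)(C)C)cc1
F4 | step 4 | 2-hydroxy-5-methoxy-3,6-diphenyl-1,4-benzoquinone | COC1=C(c2ccccc2)C(=O)C(O)=C(c2ccccc2)C1=O
F5 | step 4 | 4-(5-methoxy-2,6-dioxo-4,7-diphenyl-2,6-dihydro-1-benzofuran-3-yl)phenyl acetate | COC1=C(c2ccccc2)C2=C(c3ccc(OC(C)=O)cc3)C(=O)OC2=C(c2ccccc2)C1=O
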